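**Plan**

- Retrosynthetic cuts, in order: the two MOM ethers; the pyrone C3'–C4' bond; the enol-ester O1'–C2' acyl bond (back to a C7 propanoic acid and methyl 2-methyl-3-oxopentanoate); O1–C2 and C3–C3a of the dihydrofuran (ring B); the aryl–CH2 bond of the C3 arm.
- Enabling feature: in the pyrone ring (O1', C2'–C6') the bridge-bearing C3' sits next to the hydroxylated C4'. An enol ester that already holds O1'–C2' and O1'–C6' can therefore be closed at C3'–C4' as the last ring bond.
- Forward order: phloracetophenone (ring A) is masked so that only the hydroxyl para to the acetyl group is free. Bromine and the propanoate arm are placed on its two ortho carbons, ring B is closed by palladium heteroannulation with myrcene, the arm is joined to the β-keto ester as a Z enol ester, the pyrone ring is closed, and the MOM groups are removed.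
- Stereochemistry: the only stereocentre, C2 (R), is set by the chiral ligand on palladium in the heteroannulation and is not touched afterwards.

Key step: step 10

Assumption: the enantiomer of the sulfinamide–phosphine ligand that gives (R) at C2 with myrcene is taken to be the one that gives (R)-2-isopropenyl-2,3-dihydrobenzofurans from isoprene; if the sense proves opposite, the antipodal ligand is used. Locants 2–7a refer to the benzofuran, primed locants to the pyrone.

**Route**

Step 1
Reactants: 1 1-(2,4,6-trihydroxyphenyl)ethan-1-one (phloracetophenone)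
Product: 2 1-[4-(benzyloxy)-2,6-dihydroxyphenyl]ethan-1-one
Conditions: BnBr (1.0 equiv), K2CO3 (1.1 equiv), DMF, 0 °C → rt
Reagents that add atoms: benzyl bromide, BrCc1ccccc1
Why: Williamson etherification should go at the 4-hydroxyl, the most acidic one and the only one not hydrogen-bonded to the acetyl carbonyl, when one equivalent of halide is used.

Step 2
Reactants: 2 1-[4-(benzyloxy)-2,6-dihydroxyphenyl]ethan-1-one
Product: 3 1-[4-(benzyloxy)-2,6-bis(methoxymethoxy)phenyl]ethan-1-one
Conditions: NaH (2.5 equiv), MOMCl (2.5 equiv), DMF, 0 °C → rt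
Reagents that add atoms: chloromethyl methyl ether, COCCl
Why: Williamson-type alkylation of both sodium phenoxides gives the bis-acetal; NaH is chosen because the chelated ortho-hydroxyls react sluggishly with amine bases.

Step 3
Reactants: 3 1-[4-(benzyloxy)-2,6-bis(methoxymethoxy)phenyl]ethan-1-one
Product: 4 1-[4-hydroxy-2,6-bis(methoxymethoxy)phenyl]ethan-1-one
Conditions: H2 (1 atm), 10% Pd/C, EtOAc, rt
Reagents that add atoms: none
Why: Catalytic hydrogenolysis cleaves only the benzylic C–O bond; the MOM acetals and the hindered aryl ketone should survive short exposure at atmospheric pressure.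

Step 4
Reactants: 4 1-[4-hydroxy-2,6-bis(methoxymethoxy)phenyl]ethan-1-one
Product: 5 1-[3-bromo-4-hydroxy-2,6-bis(methoxymethoxy)phenyl]ethan-1-one
Conditions: NBS (1.0 equiv), CH2Cl2, −78 → 0 °C
Reagents that add atoms: N-bromosuccinimide, O=C1CCC(=O)N1Br
Why: Electrophilic aromatic bromination takes one of the two equivalent positions ortho to the free phenol, and the first bromine lowers ring reactivity so that one equivalent at low temperature should stop at the monobromide.

Step 5
Reactants: 5 1-[3-bromo-4-hydroxy-2,6-bis(methoxymethoxy)phenyl]ethan-1-one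
Product: 6 1-{3-bromo-5-[(dimethylamino)methyl]-4-hydroxy-2,6-bis(methoxymethoxy)phenyl}ethan-1-one
Conditions: Me2NH (40% aq.), CH2O (37% aq.), EtOH, rt
Reagents that add atoms: formaldehyde, C=O; dimethylamine, CNC
Why: Phenolic Mannich reaction: the iminium ion attacks the only unsubstituted ring carbon, which is ortho to the free hydroxyl and activated by all three oxygen substituents.

Step 6
Reactants: 6 1-{3-bromo-5-[(dimethylamino)methyl]-4-hydroxy-2,6-bis(methoxymethoxy)phenyl}ethan-1-one; 7 2,2-dimethyl-1,3-dioxane-4,6-dione (Meldrum's acid)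
Product: 9 methyl 3-[3-acetyl-5-bromo-6-hydroxy-2,4-bis(methoxymethoxy)phenyl]propanoate, via bromo dihydrocoumarin lactone 8 (not isolated)
Conditions: 7 (2.2 equiv), MeCN, 80 °C; then NaOMe (3 equiv), MeOH, 0 °C → rt; aq. NH4Cl
Reagents that add atoms: sodium methoxide, [Na+].[O-]C
Why: On heating, the Mannich base loses dimethylamine to an ortho-quinone methide that Meldrum's acid adds to in Michael fashion, the phenol lactonises with loss of acetone and CO2 to dihydrocoumarin 8, and methoxide opens this aryl ester by transesterification; the excess Meldrum's acid keeps the liberated amine protonated so that it cannot open the lactone as an amide.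

Step 7
Reactants: 9 methyl 3-[3-acetyl-5-bromo-6-hydroxy-2,4-bis(methoxymethoxy)phenyl]propanoate; 10 myrcene (7-methyl-3-methylideneocta-1,6-diene)
Product: 11 methyl 3-[(2R)-5-acetyl-4,6-bis(methoxymethoxy)-2-(6-methylhepta-1,5-dien-2-yl)-2,3-dihydro-1-benzofuran-7-yl]propanoate
Conditions: 10 (3 equiv), Pd2(dba)3·CHCl3 (5 mol %), chiral sulfinamide monophosphine TY-Phos (12 mol %), K2CO3 (2 equiv), toluene, 60 °C
Reagents that add atoms: none
Why: Heck/Tsuji–Trost (Larock-type) heteroannulation: oxidative addition of the C–Br bond to zerovalent palladium, insertion of the monosubstituted vinyl group of myrcene with aryl going to its terminal carbon, and attack of the single free phenoxide on the internal terminus of the π-allylpalladium close ring B, the chiral ligand controlling which face of that terminus is attacked and so setting C2 as R.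

Step 8
Reactants: 11 methyl 3-[(2R)-5-acetyl-4,6-bis(methoxymethoxy)-2-(6-methylhepta-1,5-dien-2-yl)-2,3-dihydro-1-benzofuran-7-yl]propanoate
Product: 12 3-[(2R)-5-acetyl-4,6-bis(methoxymethoxy)-2-(6-methylhepta-1,5-dien-2-yl)-2,3-dihydro-1-benzofuran-7-yl]propanoic acid
Conditions: LiOH (3 equiv), THF/MeOH/H2O, rt; then cold 0.5 M HCl to pH 4
Reagents that add atoms: lithium hydroxide, [Li+].[OH-]
Why: Saponification of the unhindered methyl ester; the acetals, the aryl ketone and C2, which carries no acidic hydrogen, should be unaffected by aqueous LiOH at room temperature.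

Step 9
Reactants: 12 3-[(2R)-5-acetyl-4,6-bis(methoxymethoxy)-2-(6-methylhepta-1,5-dien-2-yl)-2,3-dihydro-1-benzofuran-7-yl]propanoic acid; 13 methyl 2-methyl-3-oxopentanoate
Product: 15 methyl (2Z)-3-({3-[(2R)-5-acetyl-4,6-bis(methoxymethoxy)-2-(6-methylhepta-1,5-dien-2-yl)-2,3-dihydro-1-benzofuran-7-yl]propanoyl}oxy)-2-methylpent-2-enoate, via acid chloride 14 (not isolated)
Conditions: 1-chloro-N,N,2-trimethylprop-1-en-1-amine (1.2 equiv), CH2Cl2, 0 °C → rt; then sodium enolate of 13 (13 1.5 equiv, NaH 1.4 equiv, THF, 0 °C), −78 → 0 °C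
Reagents that add atoms: none
Why: The Ghosez reagent forms the acid chloride under neutral conditions that spare MOM ethers and alkenes, and the chelated, U-shaped sodium enolate of the α-methyl β-keto ester, hindered at carbon, should undergo O-acylation with the acyloxy group cis to the ester, giving the Z enol ester.

Step 10
Reactants: 15 methyl (2Z)-3-({3-[(2R)-5-acetyl-4,6-bis(methoxymethoxy)-2-(6-methylhepta-1,5-dien-2-yl)-2,3-dihydro-1-benzofuran-7-yl]propanoyl}oxy)-2-methylpent-2-enoate
Product: 16 1-[(2R)-7-[(6-ethyl-4-hydroxy-5-methyl-2-oxo-2H-pyran-3-yl)methyl]-4,6-bis(methoxymethoxy)-2-(6-methylhepta-1,5-dien-2-yl)-2,3-dihydro-1-benzofuran-5-yl]ethan-1-one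
Conditions: LiN(SiMe3)2 (3.5 equiv), THF, −78 → −20 °C, substrate added to the base; then cold 0.5 M HCl to pH 3–4
Reagents that add atoms: none
Why: Proposed new method: LiN(SiMe3)2 first turns the aryl methyl ketone into its lithium enolate and then removes an α-proton of the acyloxy-activated propanoate; the resulting ester enolate at C3' adds to the methyl ester carbon C4', held cis by the Z alkene, and expels methoxide (intramolecular Claisen, i.e. Dieckmann condensation), and the pyran-2,4-dione is deprotonated at once to the aromatic lithium pyronate, which makes the closure irreversible. The closest known reactions are the base-mediated Dieckmann closures of methyl O-acylsalicylates to 4-hydroxycoumarins and of α-acyloxy esters to tetronic acids; the present substrate is the open-chain vinylogue in which an enol ester replaces the aryl ester. The pyrone ring closes in the 6-exo-trig mode by forming C3'–C4', with O1'–C2' and O1'–C6' already in place. No stereocentre is created, and C2 of ring B is not affected. The step needs ring closure to outrun both expulsion of the β-keto ester enolate from the ester enolate (ketene formation) and intermolecular acyl transfer; the Z geometry (six-membered transition state), the low temperature, the inverse addition into excess base and the masking of the acetyl group as its unreactive enolate are meant to secure this.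

Step 11
Reactants: 16 1-[(2R)-7-[(6-ethyl-4-hydroxy-5-methyl-2-oxo-2H-pyran-3-yl)methyl]-4,6-bis(methoxymethoxy)-2-(6-methylhepta-1,5-dien-2-yl)-2,3-dihydro-1-benzofuran-5-yl]ethan-1-one
Product: 17 3-{[(2R)-5-acetyl-4,6-dihydroxy-2-(6-methylhepta-1,5-dien-2-yl)-2,3-dihydro-1-benzofuran-7-yl]methyl}-6-ethyl-4-hydroxy-5-methyl-2H-pyran-2-one (target)
Conditions: HCl (0.5 M in MeOH), 0 °C → rt
Reagents that add atoms: none
Why: Acid-catalysed acetal exchange with methanol removes both MOM groups, which flank the acetyl group and are activated by it, under conditions too mild to protonate the isolated alkenes or ionise the allylic aryl ether at C2, so the stereocentre should persist.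

**Compound list**

1 | 1-(2,4,6-trihydroxyphenyl)ethan-1-one (phloracetophenone) | CC(=O)c1c(O)cc(O)cc1O | starting material
2 | 1-[4-(benzyloxy)-2,6-dihydroxyphenyl]ethan-1-one | CC(=O)c1c(O)cc(OCc2ccccc2)cc1O | intermediate
3 | 1-[4-(benzyloxy)-2,6-bis(methoxymethoxy)phenyl]ethan-1-one | CC(=O)c1c(OCOC)cc(OCc2ccccc2)cc1OCOC | intermediate
4 | 1-[4-hydroxy-2,6-bis(methoxymethoxy)phenyl]ethan-1-one | CC(=O)c1c(OCOC)cc(O)cc1OCOC | intermediate
5 | 1-[3-bromo-4-hydroxy-2,6-bis(methoxymethoxy)phenyl]ethan-1-one | CC(=O)c1c(OCOC)cc(O)c(Br)c1OCOC | intermediate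
6 | 1-{3-bromo-5-[(dimethylamino)methyl]-4-hydroxy-2,6-bis(methoxymethoxy)phenyl}ethan-1-one | CC(=O)c1c(OCOC)c(CN(C)C)c(O)c(Br)c1OCOC | intermediate
7 | 2,2-dimethyl-1,3-dioxane-4,6-dione (Meldrum's acid) | CC1(C)OC(=O)CC(=O)O1 | starting material
8 | 6-acetyl-8-bromo-5,7-bis(methoxymethoxy)-3,4-dihydro-2H-1-benzopyran-2-one | CC(=O)c1c(OCOC)c2CCC(=O)Oc2c(Br)c1OCOC | intermediate (not isolated)
9 | methyl 3-[3-acetyl-5-bromo-6-hydroxy-2,4-bis(methoxymethoxy)phenyl]propanoate | COC(=O)CCc1c(OCOC)c(C(C)=O)c(OCOC)c(Br)c1O | intermediate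
10 | myrcene (7-methyl-3-methylideneocta-1,6-diene) | C=CC(=C)CCC=C(C)C | starting material
11 | methyl 3-[(2R)-5-acetyl-4,6-bis(methoxymethoxy)-2-(6-methylhepta-1,5-dien-2-yl)-2,3-dihydro-1-benzofuran-7-yl]propanoate | C=C(CCC=C(C)C)[C@H]1Cc2c(OCOC)c(C(C)=O)c(OCOC)c(CCC(=O)OC)c2O1 | intermediate
12 | 3-[(2R)-5-acetyl-4,6-bis(methoxymethoxy)-2-(6-methylhepta-1,5-dien-2-yl)-2,3-dihydro-1-benzofuran-7-yl]propanoic acid | C=C(CCC=C(C)C)[C@H]1Cc2c(OCOC)c(C(C)=O)c(OCOC)c(CCC(=O)O)c2O1 | intermediate
13 | methyl 2-methyl-3-oxopentanoate | CCC(=O)C(C)C(=O)OC | starting material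
14 | 3-[(2R)-5-acetyl-4,6-bis(methoxymethoxy)-2-(6-methylhepta-1,5-dien-2-yl)-2,3-dihydro-1-benzofuran-7-yl]propanoyl chloride | C=C(CCC=C(C)C)[C@H]1Cc2c(OCOC)c(C(C)=O)c(OCOC)c(CCC(=O)Cl)c2O1 | intermediate (not isolated)
15 | methyl (2Z)-3-({3-[(2R)-5-acetyl-4,6-bis(methoxymethoxy)-2-(6-methylhepta-1,5-dien-2-yl)-2,3-dihydro-1-benzofuran-7-yl]propanoyl}oxy)-2-methylpent-2-enoate | C=C(CCC=C(C)C)[C@H]1Cc2c(OCOC)c(C(C)=O)c(OCOC)c(CCC(=O)O/C(CC)=C(/C)C(=O)OC)c2O1 | intermediate
16 | 1-[(2R)-7-[(6-ethyl-4-hydroxy-5-methyl-2-oxo-2H-pyran-3-yl)methyl]-4,6-bis(methoxymethoxy)-2-(6-methylhepta-1,5-dien-2-yl)-2,3-dihydro-1-benzofuran-5-yl]ethan-1-one | C=C(CCC=C(C)C)[C@H]1Cc2c(OCOC)c(C(C)=O)c(OCOC)c(Cc3c(O)c(C)c(CC)oc3=O)c2O1 | intermediate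
17 | 3-{[(2R)-5-acetyl-4,6-dihydroxy-2-(6-methylhepta-1,5-dien-2-yl)-2,3-dihydro-1-benzofuran-7-yl]methyl}-6-ethyl-4-hydroxy-5-methyl-2H-pyran-2-one | C=C(CCC=C(C)C)[C@H]1Cc2c(O)c(C(C)=O)c(O)c(Cc3c(O)c(C)c(CC)oc3=O)c2O1 | target

**Step count and risks**

Total step count: 11. Longest linear sequence: 11 steps (1 → 17); compounds 7, 10 and 13 are bought.

Steps most likely to fail:

Step 10 (Proposed new method). The ester enolate may fragment to a ketene and the β-keto ester enolate, or pass its acyl group to another molecule, faster than it cyclises. The fallback uses known chemistry, sets out from 5 and comes back at 17. Bromophenol 5 is annulated with 10 under the conditions of step 7 to give 1-[(2R)-4,6-bis(methoxymethoxy)-2-(6-methylhepta-1,5-dien-2-yl)-2,3-dihydro-1-benzofuran-5-yl]ethan-1-one F1, and methanolic HCl then frees both phenols to give 1-[(2R)-4,6-dihydroxy-2-(6-methylhepta-1,5-dien-2-yl)-2,3-dihydro-1-benzofuran-5-yl]ethan-1-one F2. Separately, 3-(trimethylsilyloxy)pent-2-ene and malonyl dichloride (Et2O, −78 °C → rt) give 6-ethyl-4-hydroxy-5-methyl-2H-pyran-2-one F3, which dimethylmethylideneammonium iodide converts into 3-[(dimethylamino)methyl]-6-ethyl-4-hydroxy-5-methyl-2H-pyran-2-one F4. Heating F4 with F2 (MeCN, 80 °C) releases dimethylamine; the 3-methylidenepyran-2,4-dione so formed is attacked by C7 of F2, its only free ring carbon, in a Michael-type aromatic alkylation that gives 17 directly.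

Step 7. Oxidative addition into the doubly ortho-substituted, electron-rich bromophenoxide may be slow, or the chiral catalyst may give poor enantioselection or insertion regioselectivity with myrcene. The fallback sets out from 9 and comes back at 11. The annulation is run with an achiral catalyst suited to hindered aryl bromides (Pd(OAc)2, P(t-Bu)3, K2CO3, DMF, 80 °C) to give racemic material, and the enantiomers are separated by preparative HPLC on a chiral stationary phase. Ester 11 goes on, and methyl 3-[(2S)-5-acetyl-4,6-bis(methoxymethoxy)-2-(6-methylhepta-1,5-dien-2-yl)-2,3-dihydro-1-benzofuran-7-yl]propanoate F5 is set aside. The source of enantiopurity thus changes from catalyst control to separation.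

Step 9. The enolate may be acylated at its quaternary carbon, the E enol ester may form, or the acid chloride may lose HCl to a ketene.

**Further compounds**

F1 | step 10 | 1-[(2R)-4,6-bis(methoxymethoxy)-2-(6-methylhepta-1,5-dien-2-yl)-2,3-dihydro-1-benzofuran-5-yl]ethan-1-one | C=C(CCC=C(C)C)[C@H]1Cc2c(OCOC)c(C(C)=O)c(OCOC)cc2O1
F2 | step 10 | 1-[(2R)-4,6-dihydroxy-2-(6-methylhepta-1,5-dien-2-yl)-2,3-dihydro-1-benzofuran-5-yl]ethan-1-one | C=C(CCC=C(C)C)[C@H]1Cc2c(O)c(C(C)=O)c(O)cc2O1
F3 | step 10 | 6-ethyl-4-hydroxy-5-methyl-2H-pyran-2-one | CCc1oc(=O)cc(O)c1C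
F4 | step 10 | 3-[(dimethylamino)methyl]-6-ethyl-4-hydroxy-5-methyl-2H-pyran-2-one | CCc1oc(=O)c(CN(C)C)c(O)c1C
F5 | step 7 | methyl 3-[(2S)-5-acetyl-4,6-bis(methoxymethoxy)-2-(6-methylhepta-1,5-dien-2-yl)-2,3-dihydro-1-benzofuran-7-yl]propanoate | C=C(CCC=C(C)C)[C@@H]1Cc2c(OCOC)c(C(C)=O)c(OCOC)c(CCC(=O)OC)c2O1
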